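**Strategy.** The 19,10-lactone hides a 1,4-dicarbonyl array (C10–C5–C4–C19), and C5 is the β-carbon of both carboxyl groups. Ring B is therefore closed at the C5–C10 bond by an intramolecular Stetter reaction: a carbene-bound acyl anion at C10 adds 5-exo to C5 of a tethered 2-methylacrylate, using C9–C8–C6 of a preformed, fully oxygenated bicyclo[3.2.1]octane (rings C and D) as tether and the C6 stereocentre to set C5. The resulting C10 ketone then accepts the C1–C3 unit, the alkoxide closes the lactone, and a Claisen-type acylation (C3–C4) followed by reagent-controlled reduction completes ring A. The precursor is an enantiopure CD aldehyde–enoate built from a desymmetrised Diels–Alder anhydride.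

Key step: step 15

Remark: atoms carry the gibberellane numbers of the target (C1–C19) in all intermediates; TBS = tert-butyldimethylsilyl; α/β refer to the usual gibberellin faces (the C15–C16 bridge is β).
Assumption: the quinidine-mediated methanolysis opens the meso-anhydride in the sense known for cis-cyclohex-4-ene-1,2-dicarboxylic anhydride and gives the (1R,2S)-hemiester; if the sense is the opposite one, quinine is used instead.
Assumption: in the oxazaborolidine reduction of step 19 the quaternary C4 behaves as the large group and the vinyl carbon C2 as the small one; if the roles are reversed, the (S)-catalyst is used instead.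

Step 1
Reactants: 1 2,3-butanedione
Product: 2 2,3-bis(tert-butyldimethylsilyloxy)buta-1,3-diene
Conditions: TBSOTf (2.2 equiv), Et3N, CH2Cl2, 0 °C
Reagents that add atoms: tert-butyldimethylsilyl trifluoromethanesulfonate, CC(C)(C)[Si](C)(C)OS(=O)(=O)C(F)(F)F
Why: Double soft enolisation of the 1,2-diketone by silyl triflate and amine should give the bis(silyl enol ether); no stereocentre is formed.

Step 2
Reactants: 2 2,3-bis(tert-butyldimethylsilyloxy)buta-1,3-diene; 3 maleic anhydride
Product: 4 meso cis-4,5-bis(TBS-oxy)cyclohex-4-ene-1,2-dicarboxylic anhydride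
Conditions: toluene, 25 °C
Reagents that add atoms: none
Why: Diels–Alder reaction of the electron-rich 2,3-dioxygenated diene with maleic anhydride; suprafacial addition gives the cis (meso) anhydride, whose ring carbons become C8, C9 and C11–C14.

Step 3
Reactants: 4 meso cis-anhydride
Product: 5 (1R,2S)-4,5-bis(TBS-oxy)-2-(methoxycarbonyl)cyclohex-4-ene-1-carboxylic acid
Conditions: quinidine (1.1 equiv), MeOH (3 equiv), toluene, −55 °C
Reagents that add atoms: methanol, CO
Why: Cinchona-alkaloid-mediated desymmetrising methanolysis of a meso anhydride; the alkaloid selects one enantiotopic carbonyl and so fixes the absolute configuration (ester carbon = future C8, acid carbon = future C9).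

Step 4
Reactants: 5 (1R,2S)-hemiester; 6 3-bromoprop-1-yne
Product: 7 (1R,2S)-4,5-bis(TBS-oxy)-2-(methoxycarbonyl)-2-(prop-2-yn-1-yl)cyclohex-4-ene-1-carboxylic acid
Conditions: LiN(i-Pr)2 (2.2 equiv), THF, −78 °C; then 6, −78 → 0 °C; buffered aqueous work-up (pH 4)
Reagents that add atoms: none
Why: Alkylation of the ester-enolate/carboxylate dianion, in which the electrophile enters the enolate face anti to the neighbouring carboxylate, so that the propargyl group (C15–C17) ends trans to C10 and the quaternary centre C8 is set.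

Step 5
Reactants: 7 propargylated hemiester
Product: 9 cis-fused γ-lactone 5,6-bis(TBS-oxy)-7a-(prop-2-yn-1-yl)-3a,4,7,7a-tetrahydro-2-benzofuran-1(3H)-one, via hydroxy ester 8 (not isolated)
Conditions: i-BuOCOCl, N-methylmorpholine, THF, −15 °C; then NaBH4, MeOH, −15 → 25 °C
Reagents that add atoms: none
Why: Mixed-anhydride activation followed by borohydride reduction converts only the carboxylic acid into the primary alcohol (C10), which lactonises onto the cis methyl ester in a 5-exo-trig acyl substitution without touching a stereocentre.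

Step 6
Reactants: 9 alkynyl enediol-bis(silyl ether) γ-lactone
Product: 10 tricyclic keto lactone with 13-(TBS-oxy), 12-oxo and 16-methylene groups
Conditions: Ph3PAuCl (5 mol%), AgBF4 (5 mol%), CH2Cl2/MeOH (10:1), 25 °C
Reagents that add atoms: none
Why: Gold-catalysed Conia-ene-type 5-exo-dig carbocyclisation of a silyl enol ether onto the terminal alkyne, in which enol carbon C13 (three atoms from the alkyne) attacks C16 to close the five-membered ring D in preference to the six-membered closure through C12, the C12 oxocarbenium ion gives up its silyl group to methanol, and the tether fixes C13 (C16 on the face of C15).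

Step 7
Reactants: 10 tricyclic keto lactone
Product: 11 12α-hydroxy-13-(TBS-oxy) lactone
Conditions: LiBH(sec-Bu)3, THF, −78 °C; then H2O
Reagents that add atoms: none
Why: Bulky-hydride reduction of the cyclohexanone, in which the axial trajectory on the α face is blocked by the axial C10 methylene on C9 (1,3-diaxial), so that hydride should enter equatorially from the β face and give the axial 12α-alcohol, cis to the 13-oxygen.

Step 8
Reactants: 11 12α-hydroxy lactone
Product: 12 12α,13-bis(TBS-oxy) γ-lactone
Conditions: TBSOTf, 2,6-lutidine, CH2Cl2, 0 → 25 °C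
Reagents that add atoms: tert-butyldimethylsilyl trifluoromethanesulfonate, CC(C)(C)[Si](C)(C)OS(=O)(=O)C(F)(F)F
Why: Silyl triflate silylation of a hindered secondary alcohol under buffered conditions that spare the 13-oxygenated 16-ene unit.

Step 9
Reactants: 12 bis(silyl ether) γ-lactone
Product: 14 δ-lactone C8–C6H2–C5(=O)–O–C10H2–C9, via hydroxy ketene 13 (not isolated)
Conditions: CH2Br2, lithium 2,2,6,6-tetramethylpiperidide, THF, −78 °C; LiN(SiMe3)2; n-BuLi, −78 → −20 °C; then AcOH, THF, −78 → 25 °C
Reagents that add atoms: dibromomethane, BrCBr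
Why: Kowalski ester homologation applied to the lactone: dibromomethyllithium adds to the carbonyl, bromine–lithium exchange triggers the 1,2-shift of C8 to give the ynolate, and on protonation the ketene is trapped by the C10 hydroxyl, which inserts C6 between C8 and the carbonyl carbon (C5) without touching a stereocentre.

Step 10
Reactants: 14 δ-lactone
Product: 15 6-(hydroxymethyl) δ-lactone with C7 on the lactone face syn to C15
Conditions: LiN(i-Pr)2, THF, −78 °C; CH2O (gas, from cracked paraformaldehyde), −78 °C; aq. NH4Cl at −78 °C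
Reagents that add atoms: formaldehyde, C=O
Why: Aldol reaction of the lactone lithium enolate with formaldehyde, which should enter the enolate face anti to the pseudo-axial C8–C14 bond (the convex face of the cis-fused bicycle, syn to C15) and so set C6 with C7 in the configuration of the target.

Step 11
Reactants: 15 6-(hydroxymethyl) δ-lactone
Product: 16 6-(TBS-oxymethyl) δ-lactone
Conditions: TBSCl, imidazole, DMF, 25 °C
Reagents that add atoms: tert-butyl(chloro)dimethylsilane, CC(C)(C)[Si](C)(C)Cl
Why: Standard silylation of a primary alcohol under conditions too weakly basic to epimerise C6.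

Step 12
Reactants: 16 silylated δ-lactone
Product: 17 lactol (C5 hemiacetal, anomer mixture)
Conditions: i-Bu2AlH, CH2Cl2, −78 °C; aqueous work-up
Reagents that add atoms: none
Why: Partial reduction of the lactone stops at the lactol because the tetrahedral aluminate is stable at low temperature.

Step 13
Reactants: 17 lactol; 18 ethyl 2-(triphenyl-λ5-phosphanylidene)propanoate
Product: 19 ethyl (E)-2-methylbut-2-enoate alcohol (C8–C6H(CH2OTBS)–C5H=C4(CH3)CO2Et; C9–CH2OH)
Conditions: toluene, 90 °C
Reagents that add atoms: none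
Why: Wittig reaction of the ring-opened hydroxy aldehyde with a stabilised ylide should give the (E)-2-methyl enoate (C4, C18, C19) and free the C10 hydroxyl, C6 being safe because only a trace of aldehyde is present under nearly neutral conditions.

Step 14
Reactants: 19 enoate alcohol
Product: 20 C10 aldehyde bearing the enoate arm
Conditions: Dess–Martin periodinane, CH2Cl2, 0 → 25 °C
Reagents that add atoms: none
Why: Dess–Martin oxidation of the primary alcohol to the aldehyde under non-basic conditions that do not epimerise C9.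

Step 15
Reactants: 20 C10 aldehyde bearing the enoate arm
Product: 21 ring B ketone (10-oxo, 5β-H, C5 side chain CH(CH3)CO2Et)
Conditions: 2-(pentafluorophenyl)-6,7-dihydro-5H-pyrrolo[2,1-c][1,2,4]triazol-2-ium tetrafluoroborate (20 mol%), KN(SiMe3)2 (18 mol%), toluene, 25 °C
Reagents that add atoms: none
Why: The triazolylidene adds to the C10 aldehyde and proton transfer gives the acyl-anion equivalent, which adds to C5, the β-carbon of the 2-methylacrylate, after which proton transfer releases the carbene and the C10 ketone. The closest known reaction type is the intramolecular Stetter reaction of aliphatic aldehydes with trisubstituted unsaturated esters. Ring B (C5–C6–C8–C9–C10) closes in the 5-exo-trig mode with C9–C8–C6 as tether, the two ends being held gauche by the axial C9 and equatorial C8 bonds of the rigid bicyclo[3.2.1]octane. The new centre C5 is controlled by C6: allylic 1,3-strain with the C4 methyl places C6–H in the alkene plane, the tethered acyl anion can reach only the alkene face that carries C8, and C4 therefore ends trans to the C7 substituent (5β-H), which is also the more stable arrangement of a 2,3-disubstituted cyclopentanone; C4 itself forms as a mixture that is erased later. The step needs conjugate addition to win over carbonyl addition and over epimerisation at C9, and this is secured because the substrate holds no second aldehyde or ketone and no acidic C–H other than the aldehyde α-hydrogen, and because less base than azolium salt is used.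

Step 16
Reactants: 21 ring B ketone; 22 ethyl propiolate
Product: 24 10β-(3-ethoxy-3-oxoprop-1-ynyl) 19,10-γ-lactone, via tertiary alcohol 23 (not isolated)
Conditions: 22, n-BuLi, THF, −78 °C; then 21, −78 → −20 °C; aq. NH4Cl
Reagents that add atoms: none
Why: Addition of lithium ethyl propiolate, a weakly basic acetylide, to the enolisable cyclopentanone should occur from the β face, the α face being shielded by C11, the C5 side chain and the axial 12-silyloxy group, and the resulting 10α-alkoxide attacks the cis C19 ester (5-exo-trig) below −20 °C to close the lactone, which sets C10.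

Step 17
Reactants: 24 alkynoate γ-lactone
Product: 25 (Z)-enoate γ-lactone
Conditions: H2 (1 atm), Pd/CaCO3 poisoned with Pb(OAc)2 (Lindlar catalyst), quinoline, EtOAc, 25 °C
Reagents that add atoms: none
Why: Lindlar semi-hydrogenation by syn addition gives the (Z)-alkene C1=C2 while the hindered 1,1-disubstituted 16-ene is left alone.

Step 18
Reactants: 25 (Z)-enoate γ-lactone
Product: 26 ring A-closed 1-en-3-one 19,10-lactone
Conditions: LiN(SiMe3)2 (1.2 equiv), THF, −78 → −40 °C; AcOH at −78 °C
Reagents that add atoms: none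
Why: Intramolecular Claisen (Dieckmann-type) acylation of the lactone lithium enolate (C4 carries the only acidic C–H) by the (Z)-enoate ester closes ring A (6-exo-trig) to the non-enolisable 1-en-3-one, C3 being able to bond only to the enolate face that carries C1, which sets the quaternary centre C4, and the cold acidic quench keeps the released ethoxide from reopening the β-keto lactone.

Step 19
Reactants: 26 ring A-closed enone
Product: 27 tris(TBS) ether of the 3β-hydroxy lactone
Conditions: (R)-1-methyl-3,3-diphenyltetrahydro-1H,3H-pyrrolo[1,2-c][1,3,2]oxazaborole ((R)-Me-CBS catalyst, 20 mol%), catecholborane (2.0 equiv), toluene, −78 → −40 °C; MeOH, then pH 7 phosphate buffer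
Reagents that add atoms: none
Why: Corey–Bakshi–Shibata reduction with catecholborane reduces the enone 1,2 without hydroborating the 16-ene, and the catalyst, which binds the carbonyl lone pair on the side of the small vinyl carbon C2 and keeps the quaternary C4 away from its B-methyl group, should deliver hydride to the α face of C3 and give the 3β-alcohol against the substrate's own preference for β-face attack.

Step 20
Reactants: 27 tris(TBS) ether
Product: 28 3β,7,12α,13-tetrahydroxy 19,10-lactone (C7 alcohol)
Conditions: HF·pyridine, pyridine, THF, 0 → 25 °C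
Reagents that add atoms: none
Why: Fluoride cleavage of the three silyl ethers under mildly acidic conditions that should leave the allylic lactone and the 13-hydroxy-16-ene unit intact.

Step 21
Reactants: 28 tetraol
Product: 30 target gibberellin (3β,12α,13-trihydroxy 1,16-diene 7-carboxylic acid with the 19,10-lactone), via C7 aldehyde 29 (not isolated)
Conditions: 2,2,6,6-tetramethylpiperidin-1-oxyl (TEMPO, 20 mol%), PhI(OAc)2 (2.5 equiv), MeCN/H2O (1:1), 0 → 25 °C
Reagents that add atoms: water, O
Why: Oxoammonium (TEMPO) oxidation should take the primary alcohol in preference to the hindered secondary and tertiary alcohols and carry the aldehyde hydrate on to the acid, C6 keeping its configuration, which is also the more stable one (C7 trans to C4).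

**Compound list**

1 | 2,3-butanedione | CC(=O)C(C)=O | starting material
2 | 2,3-bis(tert-butyldimethylsilyloxy)buta-1,3-diene | C=C(O[Si](C)(C)C(C)(C)C)C(=C)O[Si](C)(C)C(C)(C)C | intermediate
3 | maleic anhydride | O=C1OC(=O)C=C1 | starting material
4 | meso cis-4,5-bis(TBS-oxy)cyclohex-4-ene-1,2-dicarboxylic anhydride | O=C1OC(=O)[C@H]2CC(O[Si](C)(C)C(C)(C)C)=C(O[Si](C)(C)C(C)(C)C)C[C@@H]12 | intermediate
5 | (1R,2S)-4,5-bis(TBS-oxy)-2-(methoxycarbonyl)cyclohex-4-ene-1-carboxylic acid (cis hemiester) | COC(=O)[C@H]1CC(O[Si](C)(C)C(C)(C)C)=C(O[Si](C)(C)C(C)(C)C)C[C@H]1C(=O)O | intermediate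
6 | 3-bromoprop-1-yne | C#CCBr | starting material
7 | (1R,2S)-4,5-bis(TBS-oxy)-2-(methoxycarbonyl)-2-(prop-2-yn-1-yl)cyclohex-4-ene-1-carboxylic acid (propargyl trans to the C1 carboxyl) | C#CC[C@]1(C(=O)OC)CC(O[Si](C)(C)C(C)(C)C)=C(O[Si](C)(C)C(C)(C)C)C[C@H]1C(=O)O | intermediate
8 | methyl 3,4-bis(TBS-oxy)-6-(hydroxymethyl)-1-(prop-2-yn-1-yl)cyclohex-3-ene-1-carboxylate (hydroxymethyl cis to the ester, configuration as in 7) | C#CC[C@]1(C(=O)OC)CC(O[Si](C)(C)C(C)(C)C)=C(O[Si](C)(C)C(C)(C)C)C[C@H]1CO | intermediate
9 | cis-fused γ-lactone 5,6-bis(TBS-oxy)-7a-(prop-2-yn-1-yl)-3a,4,7,7a-tetrahydro-2-benzofuran-1(3H)-one (C=O on C8, OCH2 = C10 on C9) | C#CC[C@]12CC(O[Si](C)(C)C(C)(C)C)=C(O[Si](C)(C)C(C)(C)C)C[C@H]1COC2=O | intermediate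
10 | tricyclic keto lactone: bicyclo[3.2.1]octane CD unit with 13-(TBS-oxy) at the bridgehead, 12-oxo and 16-methylene, γ-lactone of 9 fused at C8–C9 | C=C1C[C@]23C[C@@]1(O[Si](C)(C)C(C)(C)C)C(=O)C[C@H]2COC3=O | intermediate
11 | 12α-hydroxy analogue of 10 (12-OH cis to 13-OTBS, anti to the C15–C16 bridge) | C=C1C[C@]23C[C@@]1(O[Si](C)(C)C(C)(C)C)[C@@H](O)C[C@H]2COC3=O | intermediate
12 | 12α,13-bis(TBS-oxy) γ-lactone | C=C1C[C@]23C[C@@]1(O[Si](C)(C)C(C)(C)C)[C@@H](O[Si](C)(C)C(C)(C)C)C[C@H]2COC3=O | intermediate
13 | hydroxy ketene (C8–CH=C=O, C9–CH2OH) | C=C1C[C@]2(C=C=O)C[C@@]1(O[Si](C)(C)C(C)(C)C)[C@@H](O[Si](C)(C)C(C)(C)C)C[C@H]2CO | intermediate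
14 | δ-lactone C8–C6H2–C5(=O)–O–C10H2–C9 with 12α,13-bis(TBS-oxy) | C=C1C[C@]23C[C@@]1(O[Si](C)(C)C(C)(C)C)[C@@H](O[Si](C)(C)C(C)(C)C)C[C@H]2COC(=O)C3 | intermediate
15 | 6-(hydroxymethyl) δ-lactone, C7 syn to C15 (6β-CH2OH in the sense of the target) | C=C1C[C@]23C[C@@]1(O[Si](C)(C)C(C)(C)C)[C@@H](O[Si](C)(C)C(C)(C)C)C[C@H]2COC(=O)[C@@H]3CO | intermediate
16 | 6-(TBS-oxymethyl) δ-lactone | C=C1C[C@]23C[C@@]1(O[Si](C)(C)C(C)(C)C)[C@@H](O[Si](C)(C)C(C)(C)C)C[C@H]2COC(=O)[C@@H]3CO[Si](C)(C)C(C)(C)C | intermediate
17 | lactol (C5 hemiacetal, anomer mixture) | C=C1C[C@]23C[C@@]1(O[Si](C)(C)C(C)(C)C)[C@@H](O[Si](C)(C)C(C)(C)C)C[C@H]2COC(O)[C@@H]3CO[Si](C)(C)C(C)(C)C | intermediate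
18 | ethyl 2-(triphenyl-λ5-phosphanylidene)propanoate | CCOC(=O)C(C)=P(c1ccccc1)(c1ccccc1)c1ccccc1 | starting material
19 | CD unit with C8–C6H(CH2OTBS)–C5H=C4(CH3)CO2Et ((E)-enoate) and C9–CH2OH | C=C1C[C@]2([C@@H](CO[Si](C)(C)C(C)(C)C)/C=C(\C)C(=O)OCC)C[C@@]1(O[Si](C)(C)C(C)(C)C)[C@@H](O[Si](C)(C)C(C)(C)C)C[C@H]2CO | intermediate
20 | C10 aldehyde corresponding to 19 | C=C1C[C@]2([C@@H](CO[Si](C)(C)C(C)(C)C)/C=C(\C)C(=O)OCC)C[C@@]1(O[Si](C)(C)C(C)(C)C)[C@@H](O[Si](C)(C)C(C)(C)C)C[C@H]2C=O | intermediate
21 | ring B ketone: 10-oxo, 5β-H, C5 side chain CH(CH3)CO2Et trans to C7H2OTBS, mixture at C4 | C=C1C[C@]23C[C@@]1(O[Si](C)(C)C(C)(C)C)[C@@H](O[Si](C)(C)C(C)(C)C)C[C@H]2C(=O)[C@@H](C(C)C(=O)OCC)[C@@H]3CO[Si](C)(C)C(C)(C)C | intermediate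
22 | ethyl propiolate (ethyl prop-2-ynoate) | C#CC(=O)OCC | starting material
23 | tertiary alcohol: 10α-hydroxy, 10β-(3-ethoxy-3-oxoprop-1-ynyl), C19 ethyl ester | C=C1C[C@]23C[C@@]1(O[Si](C)(C)C(C)(C)C)[C@@H](O[Si](C)(C)C(C)(C)C)C[C@H]2[C@](O)(C#CC(=O)OCC)[C@@H](C(C)C(=O)OCC)[C@@H]3CO[Si](C)(C)C(C)(C)C | intermediate
24 | 10β-(3-ethoxy-3-oxoprop-1-ynyl) 19,10-γ-lactone, mixture at C4 | C=C1C[C@]23C[C@@]1(O[Si](C)(C)C(C)(C)C)[C@@H](O[Si](C)(C)C(C)(C)C)C[C@H]2[C@@]4(C#CC(=O)OCC)OC(=O)C(C)[C@H]4[C@@H]3CO[Si](C)(C)C(C)(C)C | intermediate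
25 | (Z)-enoate γ-lactone (10β-[(Z)-3-ethoxy-3-oxoprop-1-enyl]), mixture at C4 | C=C1C[C@]23C[C@@]1(O[Si](C)(C)C(C)(C)C)[C@@H](O[Si](C)(C)C(C)(C)C)C[C@H]2[C@@]4(/C=C\C(=O)OCC)OC(=O)C(C)[C@H]4[C@@H]3CO[Si](C)(C)C(C)(C)C | intermediate
26 | 7-O,12-O,13-O-tris(TBS) 3-oxo-1-ene 19,10-lactone with C7 as CH2O (rings A–D closed) | C=C1C[C@]23C[C@@]1(O[Si](C)(C)C(C)(C)C)[C@@H](O[Si](C)(C)C(C)(C)C)C[C@H]2[C@@]12C=CC(=O)[C@@](C)(C(=O)O1)[C@H]2[C@@H]3CO[Si](C)(C)C(C)(C)C | intermediate
27 | 7-O,12-O,13-O-tris(TBS) ether of the 3β-hydroxy 19,10-lactone with C7 as CH2O (rings A–D closed) | C=C1C[C@]23C[C@@]1(O[Si](C)(C)C(C)(C)C)[C@@H](O[Si](C)(C)C(C)(C)C)C[C@H]2[C@@]12C=C[C@H](O)[C@@](C)(C(=O)O1)[C@H]2[C@@H]3CO[Si](C)(C)C(C)(C)C | intermediate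
28 | 3β,7,12α,13-tetrahydroxy 19,10-lactone (C7 alcohol of the target) | C=C1C[C@]23C[C@@]1(O)[C@@H](O)C[C@H]2[C@@]12C=C[C@H](O)[C@@](C)(C(=O)O1)[C@H]2[C@@H]3CO | intermediate
29 | C7 aldehyde of the target | C=C1C[C@]23C[C@@]1(O)[C@@H](O)C[C@H]2[C@@]12C=C[C@H](O)[C@@](C)(C(=O)O1)[C@H]2[C@@H]3C=O | intermediate
30 | target gibberellin (number 87 of the gibberellin A series): 3β,12α,13-trihydroxy 1,16-diene 7-carboxylic acid with the 19,10-lactone | C=C1C[C@]23C[C@@]1(O)[C@@H](O)C[C@H]2[C@@]12C=C[C@H](O)[C@@](C)(C(=O)O1)[C@H]2[C@@H]3C(=O)O | target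

**Step count.** Total: 21 steps. Longest linear sequence: 21 steps (1 → 30); compounds 3, 6, 18 and 22 are purchased.

**Steps most likely to fail**

Step 15 (Stetter closure of ring B). Carbene addition to the hindered, α-branched aldehyde may be slow, so that base-mediated epimerisation at C9 or self-condensation of the aldehyde outruns the 5-exo addition. The fallback sets out from 20 and comes back at 21. Pinnick oxidation (NaClO2, NaH2PO4, 2-methylbut-2-ene, t-BuOH/H2O) gives the carboxylic acid F2, and (PhSe)2 with Bu3P converts it into the Se-phenyl selenoester F3. Bu3SnH and azobisisobutyronitrile (slow addition, benzene, 80 °C) then generate the C10 acyl radical, which cyclises 5-exo-trig onto C5 under neutral conditions with the same allylic-strain control; reduction of the α-ester radical gives 21.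

Step 6 (gold-catalysed closure of ring D). The enediol bis(silyl ether) may be protodesilylated by adventitious acid before the carbon–carbon bond forms, or the ring may close through the distal enol carbon C12 in the six-membered mode. The fallback sets out from 9 and comes back at 10. Bromine (1.0 equiv, CH2Cl2, −78 °C) oxidises the enediol bis(silyl ether), far faster than it touches the alkyne, to the alkynyl 1,2-diketone F1. A nickel-catalysed reductive alkyne–ketone cyclisation (Ni(cod)2, zerovalent nickel, 10 mol%; PBu3; tert-butyldimethylsilane; THF) then joins C16 to the nearer carbonyl carbon C13 through a five-membered oxanickelacycle and transfers the silyl group to the new tertiary alkoxide, which gives 10.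

Step 19 (reduction of the enone to the 3β-alcohol). Facial selectivity may be poor, because the catalyst has to override the substrate's preference for hydride attack on the β face, anti to the axial C4–C19 bond, which leads to the 3α-alcohol. The fallback sets out from 26 and comes back at 27, and it uses that substrate preference instead of fighting it. Luche reduction (NaBH4, CeCl3·7H2O, MeOH, −78 °C) should give the 3α-alcohol F4. Mitsunobu reaction with chloroacetic acid (Ph3P, diisopropyl azodicarboxylate, toluene, 0 °C) inverts C3 and gives the 3β-chloroacetate F5. Thiourea with NaHCO3 in EtOH at 50 °C then removes the chloroacetyl group without base strong enough to trigger retro-aldol epimerisation at C3, which gives 27.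

Further compounds
F1 | step 6 | alkynyl 1,2-diketone (γ-lactone of 9 with C12 and C13 as ketones) | C#CC[C@]12CC(=O)C(=O)C[C@H]1COC2=O
F2 | step 15 | C10 carboxylic acid corresponding to aldehyde 20 | C=C1C[C@]2([C@@H](CO[Si](C)(C)C(C)(C)C)/C=C(\C)C(=O)OCC)C[C@@]1(O[Si](C)(C)C(C)(C)C)[C@@H](O[Si](C)(C)C(C)(C)C)C[C@H]2C(=O)O
F3 | step 15 | Se-phenyl selenoester of F2 | C=C1C[C@]2([C@@H](CO[Si](C)(C)C(C)(C)C)/C=C(\C)C(=O)OCC)C[C@@]1(O[Si](C)(C)C(C)(C)C)[C@@H](O[Si](C)(C)C(C)(C)C)C[C@H]2C(=O)[Se]c1ccccc1
F4 | step 19 | 3α-alcohol (C3 epimer of 27) | C=C1C[C@]23C[C@@]1(O[Si](C)(C)C(C)(C)C)[C@@H](O[Si](C)(C)C(C)(C)C)C[C@H]2[C@@]12C=C[C@@H](O)[C@@](C)(C(=O)O1)[C@H]2[C@@H]3CO[Si](C)(C)C(C)(C)C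
F5 | step 19 | 3β-chloroacetate of 27 | C=C1C[C@]23C[C@@]1(O[Si](C)(C)C(C)(C)C)[C@@H](O[Si](C)(C)C(C)(C)C)C[C@H]2[C@@]12C=C[C@H](OC(=O)CCl)[C@@](C)(C(=O)O1)[C@H]2[C@@H]3CO[Si](C)(C)C(C)(C)C
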